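A direct plan would start from (R)-α-campholenic aldehyde A1: Wittig extension, ozonolysis of the cyclopentene to keto aldehyde A2, aldol re-closure to cyclohexenone A3, conjugate reduction–methylation and triflation to enol triflate A4, Stille coupling and Ph3P·HBr to phosphonium salt A5, twofold Wittig reaction with the C10 dialdehyde 14 to diester A6, and i-Bu2AlH reduction to the target.
Its first weak point would be the ring construction (ozonolysis to A2, aldol closure to A3, reduction–methylation): four steps would be spent on a trimethylcyclohexanone that still lacks every carbon beyond C6, with ozone having to spare an enoate and an enolate having to be methylated next to one.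
Its second weak point would be the C6–C7 bond formation through A4: triflation of a 2,2,6-trisubstituted cyclohexanone without strong base and cross-coupling at a tetrasubstituted carbon flanked by a quaternary centre, the most hindered position of the ring.
Its third weak point would be the final hydride reduction of A6: the complete, air- and light-sensitive, poorly soluble C50 polyene would be exposed to excess aluminium hydride in the last step.

**Retrosynthetic overview**
The target is cut at C11=C12 and C11'=C12' (twofold Wittig) into the C10 dialdehyde 14 and two C15 phosphonium salts 13 that already carry the free side-chain hydroxyl, so no redox step follows the polyene assembly.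
Salt 13 comes from the 2-substituted β-ionone 10, whose ring (C1–C6) is closed by forming the C1–C6 bond in a proton-initiated cyclization of the open-chain isopropenyl dienone 8, a copy of the C50 β-cyclase step; C6–C7 and C5=C6 are already in the chain, so no coupling at a tetrasubstituted ring carbon is needed.
Dienone 8 comes from (R)-limonene oxide 1: the limonene ring is opened once, its C4 stereocentre becomes C2, its isopropenyl group becomes C1/C16/C17, its ketone arm C3–C5/C18 and its aldehyde arm the hydroxyprenyl chain.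
Ring events: limonene ring opened (step 1), carotenoid ring closed once (step 5); both rings of the target come from the same C20 unit, joined in step 9.

Key step: step 5

Assumption: commercial (+)-limonene 1,2-oxide (cis/trans mixture, made from (R)-limonene) is taken as (4R)-configured. Ring atoms are numbered as in carotenoids (C1 gem-dimethyl carbon, C2 stereocentre, C5=C6 ring double bond).

**Step 1**
Reactants: 1 (4R)-limonene 1,2-oxide (cis/trans mixture)
Product: 2 (3R)-6-oxo-3-(prop-1-en-2-yl)heptanal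
Conditions: H5IO6 (1.1 equiv), THF/H2O, 0 °C → rt
Reagents that add atoms: water, O
Why: Acid-promoted epoxide hydrolysis followed in the same flask by periodate glycol cleavage (Malaprade reaction) should open the limonene ring between C1 and C2 from both epoxide diastereomers, leaves the isopropenyl group untouched and cannot epimerise the stereocentre, which is β to the new aldehyde and γ to the ketone.

**Step 2**
Reactants: 2 (3R)-6-oxo-3-(prop-1-en-2-yl)heptanal; 3 ethyl 2-(triphenylphosphoranylidene)propanoate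
Product: 4 ethyl (2E,5R)-2-methyl-8-oxo-5-(prop-1-en-2-yl)non-2-enoate
Conditions: 3 (1.05 equiv), CH2Cl2, 0 °C → rt
Reagents that add atoms: none
Why: Wittig olefination with a stabilised α-methyl ylide reacts with the aldehyde but not with the methyl ketone at room temperature and should give the E-trisubstituted enoate, the acid-stable masked form of the hydroxyprenyl side chain.

**Step 3**
Reactants: 4 ethyl (2E,5R)-2-methyl-8-oxo-5-(prop-1-en-2-yl)non-2-enoate
Product: 5 ethyl (2E,5R,8RS)-8-hydroxy-2,8-dimethyl-5-(prop-1-en-2-yl)dec-2-en-9-ynoate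
Conditions: HC≡CMgBr (1.3 equiv), THF, −30 → 0 °C; aq NH4Cl
Reagents that add atoms: ethynylmagnesium bromide, C#C[Mg]Br
Why: Grignard ethynylation (1,2-addition) of the methyl ketone is much faster than attack on the α-methyl enoate ester at low temperature, and the new carbinol centre (future C5) is formed as an epimer mixture of no consequence because it becomes trigonal in step 4.

**Step 4**
Reactants: 5 ethyl (2E,5R,8RS)-8-hydroxy-2,8-dimethyl-5-(prop-1-en-2-yl)dec-2-en-9-ynoate
Product: 8 ethyl (2E,5R,10E)-2,8-dimethyl-12-oxo-5-(prop-1-en-2-yl)trideca-2,8,10-trienoate (8E/8Z mixture), via propargyl isopropenyl ether 6 (not isolated), via allenyl ketone 7 (not isolated)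
Conditions: 2-methoxypropene (5 equiv), p-TsOH (0.5 mol %), toluene, sealed tube, 100 °C; then NaOEt (0.1 equiv), EtOH, 0 °C
Reagents that add atoms: 2-methoxypropene, COC(C)=C
Why: Saucy–Marbet reaction, in which acid-catalysed exchange gives the propargyl isopropenyl ether, its [3,3]-sigmatropic (propargyl Claisen) rearrangement gives the β-allenyl ketone and ethoxide moves the allene into conjugation, so that C7–C9 and the C5=C6 double bond are installed in the open chain, both C5=C6 isomers being usable in step 5.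

**Step 5**
Reactants: 8 ethyl (2E,5R,10E)-2,8-dimethyl-12-oxo-5-(prop-1-en-2-yl)trideca-2,8,10-trienoate (8E/8Z mixture)
Product: 10 ethyl (2E)-2-methyl-4-{(1R)-2,2,4-trimethyl-3-[(1E)-3-oxobut-1-en-1-yl]cyclohex-3-en-1-yl}but-2-enoate, via ring cation 9 (not isolated)
Conditions: H2SO4 (96 %, 5 equiv), CH2Cl2, −20 → 0 °C; then ice/aq NaHCO3
Reagents that add atoms: none
Why: This is a proton-initiated cation–olefin cyclization that copies the C50 β-cyclase step: Markovnikov protonation of the isopropenyl group, the only electron-rich π bond because the enoate and the dienone are deactivated by their carbonyl groups, gives the tertiary C1 cation, C6 of the C5=C6 bond attacks it, and ring cation 9 loses the C6 proton to give the conjugated β-ring. The closest known reaction type is the sulfuric acid cyclization of pseudoionone to β-ionone and of 9-methylpseudoionone to the irones, which also carry a substituent at C2. The ring closes in a 6-endo-trig mode through a chair-like transition state with the C2 side chain equatorial, and this single C1–C6 bond completes the trimethylcyclohexene with its tetrasubstituted double bond and the C6–C7 link already in place. No stereocentre is created, since C6 ends trigonal, so both C5=C6 isomers of 8 and the kinetic α- and γ-double-bond isomers, which the acid re-protonates to 9, converge on 10. The step needs site-selective protonation, β-selective proton loss and retention at C2: the first is secured by the carbonyl deactivation of the other alkenes, the second by thermodynamic control in concentrated acid, and the third by the fact that C2 is not a reacting atom, that its C–H bond is gauche to the vacant orbital at C1 in the chair with the side chain equatorial and so badly placed for a 1,2-hydride shift, and that capture by the tethered alkene at low temperature should outrun such a shift, as capture outruns it when acids add to the isopropenyl group of limonene.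

**Step 6**
Reactants: 10 ethyl (2E)-2-methyl-4-{(1R)-2,2,4-trimethyl-3-[(1E)-3-oxobut-1-en-1-yl]cyclohex-3-en-1-yl}but-2-enoate
Product: 11 ethyl (2E)-4-{(1R)-3-[(1E,3RS)-3-hydroxy-3-methylpenta-1,4-dien-1-yl]-2,2,4-trimethylcyclohex-3-en-1-yl}-2-methylbut-2-enoate
Conditions: CH2=CHMgBr (1.2 equiv), LaCl3·2LiCl (1.0 equiv), THF, −40 → −10 °C; aq NH4Cl
Reagents that add atoms: vinylmagnesium bromide, C=C[Mg]Br
Why: 1,2-Addition of a vinyl Grignard reagent to the β-ionone-type methyl ketone (the vinyl-β-ionol synthesis), with LaCl3·2LiCl activating the hindered ketone so that it is attacked in preference to the α-methyl enoate ester, gives a carbinol whose new centre is ionised in step 8 and needs no control.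

**Step 7**
Reactants: 11 ethyl (2E)-4-{(1R)-3-[(1E,3RS)-3-hydroxy-3-methylpenta-1,4-dien-1-yl]-2,2,4-trimethylcyclohex-3-en-1-yl}-2-methylbut-2-enoate
Product: 12 (2E)-4-{(1R)-3-[(1E,3RS)-3-hydroxy-3-methylpenta-1,4-dien-1-yl]-2,2,4-trimethylcyclohex-3-en-1-yl}-2-methylbut-2-en-1-ol
Conditions: i-Bu2AlH (3.5 equiv), CH2Cl2, −78 °C; aq potassium sodium tartrate
Reagents that add atoms: none
Why: i-Bu2AlH reduces the conjugated ester in a 1,2-sense to the E-allylic alcohol without touching the alkenes, the tertiary alkoxide is inert, and the neutral tartrate work-up spares the acid-labile doubly allylic carbinol, so that the side-chain hydroxyl of the target is set free before any polyene exists.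

**Step 8**
Reactants: 12 (2E)-4-{(1R)-3-[(1E,3RS)-3-hydroxy-3-methylpenta-1,4-dien-1-yl]-2,2,4-trimethylcyclohex-3-en-1-yl}-2-methylbut-2-en-1-ol
Product: 13 [(2E,4E)-5-{(5R)-5-[(2E)-4-hydroxy-3-methylbut-2-en-1-yl]-2,6,6-trimethylcyclohex-1-en-1-yl}-3-methylpenta-2,4-dien-1-yl]triphenylphosphonium bromide
Conditions: Ph3P·HBr (1.0 equiv), MeOH, 0 °C → rt, dark
Reagents that add atoms: triphenylphosphine hydrobromide, [Br-].c1ccc(cc1)[PH+](c1ccccc1)c1ccccc1
Why: In this acid-mediated allylic transposition to the phosphonium salt, Ph3P·HBr should ionise only the tertiary doubly allylic carbinol, which gives a delocalised trienyl cation that PPh3 captures at the unhindered terminal carbon with the 9E geometry favoured under these equilibrating conditions, while the primary 2-methylallylic side-chain alcohol cannot form a comparably stabilised cation at this temperature.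

**Step 9**
Reactants: 13 the C15 hydroxy phosphonium bromide (2.1 equiv); 14 (2E,4E,6E)-2,7-dimethylocta-2,4,6-trienedial
Product: 17 (2R,2'R)-2,2'-bis[(2E)-4-hydroxy-3-methylbut-2-en-1-yl]-β,β-carotene (CNP0359519.1), via C15 ylide 15 (not isolated), via C30 hydroxy aldehyde 16 (not isolated)
Conditions: NaOMe (2.3 equiv), MeOH/CH2Cl2, −10 °C → rt, dark; then EtOH, reflux (Z → E)
Reagents that add atoms: none
Why: Twofold Wittig olefination of the C10 dialdehyde with the semistabilised allylic ylide (the C15 + C10 + C15 carotenoid assembly) forms C11=C12 and C11'=C12', tolerates the free hydroxyl groups in methanolic methoxide, gives E/Z mixtures at the new bonds that heating should convert into the all-E polyene because the 11Z isomers are sterically strained, and delivers the target with no later redox or deprotection step.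

**Compound list**
1 | (4R)-limonene 1,2-oxide, (4R)-1-methyl-4-(prop-1-en-2-yl)-7-oxabicyclo[4.1.0]heptane (cis/trans mixture) | CC12OC1C[C@@H](CC2)C(=C)C | starting material
2 | (3R)-6-oxo-3-(prop-1-en-2-yl)heptanal | O=CC[C@@H](CCC(C)=O)C(=C)C | intermediate
3 | ethyl 2-(triphenylphosphoranylidene)propanoate | CCOC(=O)C(C)=P(c1ccccc1)(c1ccccc1)c1ccccc1 | starting material
4 | ethyl (2E,5R)-2-methyl-8-oxo-5-(prop-1-en-2-yl)non-2-enoate | CCOC(=O)/C(C)=C/C[C@@H](CCC(C)=O)C(=C)C | intermediate
5 | ethyl (2E,5R,8RS)-8-hydroxy-2,8-dimethyl-5-(prop-1-en-2-yl)dec-2-en-9-ynoate (C8 epimers) | CCOC(=O)/C(C)=C/C[C@@H](CCC(C)(O)C#C)C(=C)C | intermediate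
6 | ethyl (2E,5R)-2,8-dimethyl-5-(prop-1-en-2-yl)-8-(prop-1-en-2-yloxy)dec-2-en-9-ynoate | CCOC(=O)/C(C)=C/C[C@@H](CCC(C)(OC(C)=C)C#C)C(=C)C | intermediate (not isolated)
7 | ethyl (2E,5R)-2,8-dimethyl-12-oxo-5-(prop-1-en-2-yl)trideca-2,8,9-trienoate (allene isomers) | CCOC(=O)/C(C)=C/C[C@@H](CCC(C)=C=CCC(C)=O)C(=C)C | intermediate (not isolated)
8 | ethyl (2E,5R,10E)-2,8-dimethyl-12-oxo-5-(prop-1-en-2-yl)trideca-2,8,10-trienoate (8E/8Z mixture) | CCOC(=O)/C(C)=C/C[C@@H](CCC(C)=C/C=C/C(C)=O)C(=C)C | intermediate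
9 | (4R)-4-[(2E)-4-ethoxy-3-methyl-4-oxobut-2-en-1-yl]-1,3,3-trimethyl-2-[(1E)-3-oxobut-1-en-1-yl]cyclohexan-1-ylium hydrogensulfate (C2 epimers) | C[C+]1CC[C@H](C/C=C(\C)C(=O)OCC)C(C)(C)C1/C=C/C(C)=O.OS(=O)(=O)[O-] | intermediate (not isolated)
10 | ethyl (2E)-2-methyl-4-{(1R)-2,2,4-trimethyl-3-[(1E)-3-oxobut-1-en-1-yl]cyclohex-3-en-1-yl}but-2-enoate | CC1=C(/C=C/C(C)=O)C(C)(C)[C@@H](C/C=C(\C)C(=O)OCC)CC1 | intermediate
11 | ethyl (2E)-4-{(1R)-3-[(1E,3RS)-3-hydroxy-3-methylpenta-1,4-dien-1-yl]-2,2,4-trimethylcyclohex-3-en-1-yl}-2-methylbut-2-enoate (carbinol epimers) | CC1=C(/C=C/C(C)(O)C=C)C(C)(C)[C@@H](C/C=C(\C)C(=O)OCC)CC1 | intermediate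
12 | (2E)-4-{(1R)-3-[(1E,3RS)-3-hydroxy-3-methylpenta-1,4-dien-1-yl]-2,2,4-trimethylcyclohex-3-en-1-yl}-2-methylbut-2-en-1-ol (carbinol epimers) | CC1=C(/C=C/C(C)(O)C=C)C(C)(C)[C@@H](C/C=C(\C)CO)CC1 | intermediate
13 | [(2E,4E)-5-{(5R)-5-[(2E)-4-hydroxy-3-methylbut-2-en-1-yl]-2,6,6-trimethylcyclohex-1-en-1-yl}-3-methylpenta-2,4-dien-1-yl]triphenylphosphonium bromide | CC1=C(/C=C/C(C)=C/C[P+](c2ccccc2)(c2ccccc2)c2ccccc2)C(C)(C)[C@@H](C/C=C(\C)CO)CC1.[Br-] | intermediate
14 | (2E,4E,6E)-2,7-dimethylocta-2,4,6-trienedial | O=C/C(C)=C/C=C/C=C(C)/C=O | starting material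
15 | (2E)-2-methyl-4-{(1R)-2,2,4-trimethyl-3-[(1E,3E)-3-methyl-5-(triphenyl-λ5-phosphanylidene)penta-1,3-dien-1-yl]cyclohex-3-en-1-yl}but-2-en-1-ol | CC1=C(/C=C/C(C)=C/C=P(c2ccccc2)(c2ccccc2)c2ccccc2)C(C)(C)[C@@H](C/C=C(\C)CO)CC1 | intermediate (not isolated)
16 | (2E,4E,6E,8E,10E,12E)-13-{(5R)-5-[(2E)-4-hydroxy-3-methylbut-2-en-1-yl]-2,6,6-trimethylcyclohex-1-en-1-yl}-2,7,11-trimethyltrideca-2,4,6,8,10,12-hexaenal (C11=C12 drawn E) | CC1=C(/C=C/C(C)=C/C=C/C(C)=C/C=C/C=C(C)/C=O)C(C)(C)[C@@H](C/C=C(\C)CO)CC1 | intermediate (not isolated)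
17 | (2R,2'R)-2,2'-bis[(2E)-4-hydroxy-3-methylbut-2-en-1-yl]-β,β-carotene | CC1=C(/C=C/C(C)=C/C=C/C(C)=C/C=C/C=C(C)/C=C/C=C(C)/C=C/C2=C(C)CC[C@H](C/C=C(\C)CO)C2(C)C)C(C)(C)[C@@H](C/C=C(\C)CO)CC1 | target

**Step count and risks**
Total step count: 9. Longest linear sequence: 9 (steps 1–9).

Steps most likely to fail:

1. Step 5 (key step). The open C1 cation may lose configuration at C2 by a 1,2-hydride shift or by proton loss to the tetrasubstituted alkene before the ring closes, or proton loss from the ring cation may stop at unconjugated double-bond isomers. The fallback sets out from 8 and comes back at 10. The isopropenyl group would be activated by divalent mercury instead of a proton: Hg(OTf)2·PhNMe2 (1.2 equiv) in MeNO2 at −20 °C, then aq NaCl, should close the same C1–C6 bond through a bridged mercurinium ion that cannot undergo a hydride shift. This should give the kinetic α-type organomercurial ethyl (2E)-4-{(1R)-2-[(chloromercurio)methyl]-2,4-dimethyl-3-[(1E)-3-oxobut-1-en-1-yl]cyclohex-4-en-1-yl}-2-methylbut-2-enoate F1 (diastereomer mixture). Bu3SnH (AIBN, toluene, 60 °C) would replace mercury by hydrogen to give the α-isomer ethyl (2E)-2-methyl-4-{(1R)-2,2,4-trimethyl-3-[(1E)-3-oxobut-1-en-1-yl]cyclohex-4-en-1-yl}but-2-enoate F2. A brief treatment with cold H2SO4, harmless once C1 is quaternary, would then move the double bond into conjugation to give 10.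

2. Step 8. The primary side-chain alcohol may ionise as well, or the hydroxy salt may resist purification. The fallback sets out from 10 and 14 and comes back at 17, with the phosphorus moved to the central unit so that no free hydroxyl meets the acidic salt formation.
   - Horner–Wadsworth–Emmons olefination of 10 with (EtO)2P(O)CH2CN (NaH, THF) would give the nitrile ethyl (2E)-4-{(1R)-3-[(1E,3E)-4-cyano-3-methylbuta-1,3-dien-1-yl]-2,2,4-trimethylcyclohex-3-en-1-yl}-2-methylbut-2-enoate F3, the 9Z isomer being removed by chromatography.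
   - i-Bu2AlH would turn nitrile into aldehyde and ester into alcohol in one operation to give (2E,4E)-5-{(5R)-5-[(2E)-4-hydroxy-3-methylbut-2-en-1-yl]-2,6,6-trimethylcyclohex-1-en-1-yl}-3-methylpenta-2,4-dienal F4.
   - NaBH4 would reduce 14 to (2E,4E,6E)-2,7-dimethylocta-2,4,6-triene-1,8-diol F5, and Ph3P·HBr (2 equiv, MeOH) would give [(2E,4E,6E)-2,7-dimethylocta-2,4,6-triene-1,8-diyl]bis(triphenylphosphonium) dibromide F6.
   - Twofold Wittig reaction of F6 with F4 (NaOMe, MeOH/CH2Cl2, then thermal Z → E equilibration) would give 17.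

3. Step 6. The Grignard reagent may also attack the ester, or may enolise the methyl ketone. The fallback sets out from 10 and comes back at 13, with the two carbons added by olefination instead of 1,2-addition. Horner–Wadsworth–Emmons reaction with triethyl phosphonoacetate (NaH, THF) would give ethyl (2E,4E)-5-{(5R)-5-[(2E)-4-ethoxy-3-methyl-4-oxobut-2-en-1-yl]-2,6,6-trimethylcyclohex-1-en-1-yl}-3-methylpenta-2,4-dienoate F7 (9E/9Z mixture, not separated). i-Bu2AlH would reduce both esters to (2E,4E)-5-{(5R)-5-[(2E)-4-hydroxy-3-methylbut-2-en-1-yl]-2,6,6-trimethylcyclohex-1-en-1-yl}-3-methylpenta-2,4-dien-1-ol F8. Ph3P·HBr would ionise the dienylic alcohol of F8 to the same trienyl cation as 12 and give 13, the C9=C10 geometry being reset at the cation stage.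

**Further compounds**
F1 | step 5 | ethyl (2E)-4-{(1R)-2-[(chloromercurio)methyl]-2,4-dimethyl-3-[(1E)-3-oxobut-1-en-1-yl]cyclohex-4-en-1-yl}-2-methylbut-2-enoate | CC1=CC[C@H](C/C=C(\C)C(=O)OCC)C(C)(C[Hg]Cl)C1/C=C/C(C)=O
F2 | step 5 | ethyl (2E)-2-methyl-4-{(1R)-2,2,4-trimethyl-3-[(1E)-3-oxobut-1-en-1-yl]cyclohex-4-en-1-yl}but-2-enoate | CC1=CC[C@H](C/C=C(\C)C(=O)OCC)C(C)(C)C1/C=C/C(C)=O
F3 | step 8 | ethyl (2E)-4-{(1R)-3-[(1E,3E)-4-cyano-3-methylbuta-1,3-dien-1-yl]-2,2,4-trimethylcyclohex-3-en-1-yl}-2-methylbut-2-enoate | CC1=C(/C=C/C(C)=C/C#N)C(C)(C)[C@@H](C/C=C(\C)C(=O)OCC)CC1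
F4 | step 8 | (2E,4E)-5-{(5R)-5-[(2E)-4-hydroxy-3-methylbut-2-en-1-yl]-2,6,6-trimethylcyclohex-1-en-1-yl}-3-methylpenta-2,4-dienal | CC1=C(/C=C/C(C)=C/C=O)C(C)(C)[C@@H](C/C=C(\C)CO)CC1
F5 | step 8 | (2E,4E,6E)-2,7-dimethylocta-2,4,6-triene-1,8-diol | OC/C(C)=C/C=C/C=C(C)/CO
F6 | step 8 | [(2E,4E,6E)-2,7-dimethylocta-2,4,6-triene-1,8-diyl]bis(triphenylphosphonium) dibromide | [Br-].[Br-].c1ccccc1[P+](c1ccccc1)(c1ccccc1)C/C(C)=C/C=C/C=C(C)/C[P+](c1ccccc1)(c1ccccc1)c1ccccc1
F7 | step 6 | ethyl (2E,4E)-5-{(5R)-5-[(2E)-4-ethoxy-3-methyl-4-oxobut-2-en-1-yl]-2,6,6-trimethylcyclohex-1-en-1-yl}-3-methylpenta-2,4-dienoate | CC1=C(/C=C/C(C)=C/C(=O)OCC)C(C)(C)[C@@H](C/C=C(\C)C(=O)OCC)CC1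
F8 | step 6 | (2E,4E)-5-{(5R)-5-[(2E)-4-hydroxy-3-methylbut-2-en-1-yl]-2,6,6-trimethylcyclohex-1-en-1-yl}-3-methylpenta-2,4-dien-1-ol | CC1=C(/C=C/C(C)=C/CO)C(C)(C)[C@@H](C/C=C(\C)CO)CC1
A1 | direct plan | (R)-α-campholenic aldehyde, 2-[(1R)-2,2,3-trimethylcyclopent-3-en-1-yl]acetaldehyde | CC1=CC[C@H](CC=O)C1(C)C
A2 | direct plan | ethyl (2E,5S)-2,6,6-trimethyl-7-oxo-5-(2-oxoethyl)oct-2-enoate | CC(=O)C(C)(C)[C@H](CC=O)C/C=C(\C)C(=O)OCC
A3 | direct plan | ethyl (2E)-4-[(1R)-2,2-dimethyl-3-oxocyclohex-4-en-1-yl]-2-methylbut-2-enoate | O=C1C=CC[C@H](C/C=C(\C)C(=O)OCC)C1(C)C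
A4 | direct plan | ethyl (2E)-2-methyl-4-[(1R)-2,2,4-trimethyl-3-{[(trifluoromethyl)sulfonyl]oxy}cyclohex-3-en-1-yl]but-2-enoate | CC1=C(OS(=O)(=O)C(F)(F)F)C(C)(C)[C@@H](C/C=C(\C)C(=O)OCC)CC1
A5 | direct plan | [(2E,4E)-5-{(5R)-5-[(2E)-4-ethoxy-3-methyl-4-oxobut-2-en-1-yl]-2,6,6-trimethylcyclohex-1-en-1-yl}-3-methylpenta-2,4-dien-1-yl]triphenylphosphonium bromide | CC1=C(/C=C/C(C)=C/C[P+](c2ccccc2)(c2ccccc2)c2ccccc2)C(C)(C)[C@@H](C/C=C(\C)C(=O)OCC)CC1.[Br-]
A6 | direct plan | (2R,2'R)-2,2'-bis[(2E)-4-ethoxy-3-methyl-4-oxobut-2-en-1-yl]-β,β-carotene | CC1=C(/C=C/C(C)=C/C=C/C(C)=C/C=C/C=C(C)/C=C/C=C(C)/C=C/C2=C(C)CC[C@H](C/C=C(\C)C(=O)OCC)C2(C)C)C(C)(C)[C@@H](C/C=C(\C)C(=O)OCC)CC1
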